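In a one-step world, whatever leaves the starting material turns up as ring, and the two readings add up to the charge. Red refuses this. At 12.0 min it reads 16.6 % starting material and 23.4 % ring, so 60.0 % of the charge stands elsewhere. At one starting material per impurity, the protic impurity could hold 1.00 % of it. I read the remainder as open dimer, the resting state of the starting material here.

| flask | starting material | protic impurity | remark | time |
|---|---|---|---|---|
| green | 1.3 M | 0.0182 M | run made earlier |  |
| amber | 2 M | 0.0182 M | run made earlier |  |
| red | 0.91 M | 0.0091 M | run made earlier |  |
| oak | 0.91 M | 0.0182 M |  | 12 min |
| alder | 0.91 M | 0.0182 M |  | 15 min |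
| cedar | 0.91 M | 0.0182 M |  | 10 min |

| run | time / min | ring / % | starting material / % |
|---|---|---|---|
| green | 1.50 | 5.8 | 26.8 |
| green | 4.00 | 9.9 | 16.5 |
| green | 8.00 | 15.3 | 15.2 |
| green | 12.0 | 20.1 | 14.9 |
| amber | 1.00 | 4.1 | 26.0 |
| amber | 2.00 | 5.4 | 17.1 |
| amber | 5.00 | 9.1 | 13.6 |
| amber | 12.0 | 16.8 | 13.1 |
| red | 1.50 | 6.9 | 32.7 |
| red | 4.00 | 11.8 | 19.7 |
| red | 8.00 | 17.3 | 17.6 |
| red | 12.0 | 23.4 | 16.6 |

(readings scatter by 0.3 percentage points)

- a species is counted by the starting material in it: one open dimer counts as two
- a reading or a percentage of ring counts all its forms, free or not

1. which of the two there is more of at the end, counted by the starting material in each, oak (open dimer / ring)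
2. which of the two there is more of at the end, counted by the starting material in each, alder (open dimer / ring)
3. which of the two there is more of at the end, counted by the starting material in each, cedar (open dimer / ring)
4. final ring, as a percentage of the starting material charged, in oak
5. final ring, as a percentage of the starting material charged, in alder
6. final ring, as a percentage of the starting material charged, in cedar

The bench rule says that ring climbs in a straight line once the free fraction has levelled. From red, between 4.00 min and 12.0 min, with the middle reading as the free fraction:

κ = (23.4 % − 11.8 %) / (12.0 min − 4.00 min) / 17.6 % = 0.0824 min⁻¹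

Call this the ring clock: the fraction of the charge gained as ring per minute, for each unit of free fraction.

Where does the rule stop? Compare two rates and watch the ratio of free fraction lost to ring gained. In red it is 2.65 between 1.50 min and 4.00 min, so the free fraction falls faster than ring rises, and the straight line fails there. Between 4.00 min and 12.0 min the ratio reads 0.267, so ring rises faster than the free fraction falls, and I read the difference as coming out of the open dimer. Read from these points, the border in red lies near 4.00 min, and even the 10 min of cedar stands later.

Oak, alder and cedar carry more impurity than red, and at one starting material per impurity the extra takes 1.00 % of the charge. My own reckoning scales red by that and holds the free fraction at its last reading: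

ring = (1 − 1.00 %) × (23.4 % + κ × 16.6 % × (t − 12.0 min))

- oak: 23.2 %
- alder: 27.2 %
- cedar: 20.5 %

By balance, alder keeps about 54.2 % as open dimer, more than its ring. My figures for oak and cedar are lower in ring, so I say open dimer for all of them.

The forecast, finding that “ring growth tracks free starting material”, gives 23.2 % for oak, 27.3 % for alder and 20.3 % for cedar, slightly apart from mine in the last two, and says open dimer for oak, open dimer for alder and open dimer for cedar.

The flasks give ring at 23.2 % in oak, 27.2 % in alder and 20.5 % in cedar, and open dimer at 58.1 %, 54.6 % and 60.5 % in the same order.

starting material + protic impurity → quenched substrate (k = 1.60 L mol⁻¹ min⁻¹); starting material → ring (k = 0.0820 min⁻¹); 2 starting material ⇌ open dimer (K = 8.80 L mol⁻¹, k = 0.750 L mol⁻¹ min⁻¹); crystals ⇌ ring, rate k4*(cs4 - [ring]) while solid is left; crystals form when [ring] > cs4 (solubility = 0.370 M, k = 6.50 min⁻¹); starting material → decomposition product (k = 3.70 × 10⁻⁴ min⁻¹) Alder holds 1.98 % of the charge as quenched substrate, with 0.79 % of its own impurity left. The neighbour of alder charged with 0.23 M of starting material and read at the same time has 20.3 % free, against 16.0 % in alder. Put into the clock, those two figures give 0.0167 min⁻¹ against 0.0132 min⁻¹, each as a share of its own charge. The ring of that neighbour stands at 42.0 %.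

Readings and results stem from a simulated flask on assumed constants.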